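The dihydrofuran ring is traced back to a benzofuran whose O1–C2–C3 unit is the enol oxygen, carbonyl carbon and α-carbon of a β-keto ester. The key step exploits the adjacency of C7a and C3a on the benzo ring, next to the C7 oxygen. 2-Bromo-1-iodo-3-(methoxymethoxy)benzene acts as a graded 1,2-dielectrophile, and one copper-catalysed operation joins C3 to C3a (C–I site) and O1 to C7a (C–Br site). Its precursors are this dihalide and an aroylacetate. Face-selective hydrogenation with C3 epimerisation then sets the trans-(2S,3S) pair. The C3 carboxyl group directs C4–H olefination with a danshensu acrylate before methylation and acidolysis.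

Key step: step 5

Assumption: (R)-3-(3,4-dihydroxyphenyl)lactic acid (danshensu) is taken as a commercial chiral-pool material (also sold as its sodium salt).
Assumption: the sense of induction of the Ru–NHC catalyst on 9 cannot be assigned in advance. The (R,R) ligand is written, and its antipode would be used if a test run shows the 2R series.

Step 1
Reactants: 1 3-iodophenol
Product: 2 1-iodo-3-(methoxymethoxy)benzene
Conditions: MOMCl, i-Pr2NEt, CH2Cl2, 0 °C → rt
Reagents that add atoms: chloromethyl methyl ether (MOMCl), COCCl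
Why: O-alkylation of the phenol (Williamson type, MOM acetal formation) should be clean, and OMOM is chosen because it directs the lithiation of step 2 and resists base, copper and hydrogenation.

Step 2
Reactants: 2 1-iodo-3-(methoxymethoxy)benzene
Product: 4 2-bromo-1-iodo-3-(methoxymethoxy)benzene, via aryllithium 3 (not isolated)
Conditions: LDA (commercial solution, 1.1 equiv), THF, −78 °C; then BrCl2C–CCl2Br, −78 °C → rt
Reagents that add atoms: 1,2-dibromo-1,1,2,2-tetrachloroethane, BrC(Cl)(Cl)C(Cl)(Cl)Br
Why: Directed ortho-metalation: C2–H lies between the coordinating OMOM group and the acidifying iodine, so the amide base (which does not exchange iodine) should deprotonate only there, and aryllithium 3 is brominated by halophilic attack at −78 °C before loss of LiI to an aryne can compete.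

Step 3
Reactants: 5 3',4'-dihydroxyacetophenone
Product: 6 1-[3,4-bis(methoxymethoxy)phenyl]ethanone
Conditions: MOMCl (2.5 equiv), i-Pr2NEt, CH2Cl2, 0 °C → rt
Reagents that add atoms: chloromethyl methyl ether (MOMCl), COCCl
Why: Double MOM protection (Williamson type) of the catechol masks the acidic OH groups for the enolate and copper chemistry that follows.

Step 4
Reactants: 6 1-[3,4-bis(methoxymethoxy)phenyl]ethanone
Product: 7 benzyl 3-[3,4-bis(methoxymethoxy)phenyl]-3-oxopropanoate
Conditions: NaH (2.2 equiv), (BnO)2CO, THF, reflux; AcOH quench, 0 °C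
Reagents that add atoms: dibenzyl carbonate, O=C(OCc1ccccc1)OCc1ccccc1
Why: Crossed Claisen condensation of the methyl ketone enolate with a non-enolisable carbonate, driven by deprotonation of the β-keto ester formed; the benzyl ester is chosen for neutral removal in step 7.

Step 5
Reactants: 4 2-bromo-1-iodo-3-(methoxymethoxy)benzene; 7 benzyl 3-[3,4-bis(methoxymethoxy)phenyl]-3-oxopropanoate
Product: 9 benzyl 2-[3,4-bis(methoxymethoxy)phenyl]-7-(methoxymethoxy)-1-benzofuran-3-carboxylate, via C-arylated keto ester 8 (not isolated)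
Conditions: CuI (10 mol %), K2CO3 (3 equiv), THF, 100 °C, sealed tube, Ar
Reagents that add atoms: none
Why: The potassium enolate of 7 binds Cu(I) as an O,O-chelate and serves as its own ligand, the C–I bond of 4 adds oxidatively, C–C reductive elimination gives 8 (Hurtley-type C-arylation), and the re-formed enolate oxygen of 8 is then arylated at the neighbouring C–Br bond (intramolecular Ullmann ether synthesis). The closest known reaction type is the CuI-catalysed domino synthesis of 2,3-disubstituted benzofurans from 1-bromo-2-iodoarenes and β-keto esters. The furan ring closes as a five-membered ring by C(sp2)–O reductive elimination from a six-membered aryl–Cu(III)–enolate chelate, formally a 5-exo substitution at C7a. No stereocentre is formed, because C2 and C3 emerge sp2 and are set in step 6. The step needs site selectivity (carbon to C3a, oxygen to C7a), secured by the reactivity gap C–I >> C–Br and by the lower hindrance at the iodide, and it needs C- over O-arylation in the first coupling, the normal preference of soft 1,3-dicarbonyl enolates on copper. Aromatisation to the benzofuran removes 8 from the retro-Claisen equilibrium, and the MOM oxygen next to bromine may help to bring copper to that hindered site.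

Step 6
Reactants: 9 benzyl 2-[3,4-bis(methoxymethoxy)phenyl]-7-(methoxymethoxy)-1-benzofuran-3-carboxylate
Product: 11 benzyl (2S,3S)-2-[3,4-bis(methoxymethoxy)phenyl]-7-(methoxymethoxy)-2,3-dihydro-1-benzofuran-3-carboxylate (trans), via cis ester 10 (not isolated)
Conditions: [Ru(cod)(2-methylallyl)2] (5 mol %), (R,R)-SINpEt·HBF4 (10 mol %), KOt-Bu (15 mol %), toluene, H2 (100 bar), 40 °C; then DBU (20 mol %), CH2Cl2, rt
Reagents that add atoms: none
Why: Proposed new method: chiral Ru–bis(NHC) complexes hydrogenate the C2=C3 bond of 2-arylbenzofurans by syn delivery of H2 to one face while sparing benzenoid rings and esters (closest known type: asymmetric hydrogenation of 2-substituted benzofurans); the extension is to a tetrasubstituted, ester-conjugated C2=C3 bond, where catalyst control of the face should set C2 (S) and give the cis-(2S,3R) ester 10, after which DBU epimerises the acidic C3–H to the thermodynamically favoured trans-(2S,3S) ester 11 without touching C2.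

Step 7
Reactants: 11 benzyl (2S,3S)-2-[3,4-bis(methoxymethoxy)phenyl]-7-(methoxymethoxy)-2,3-dihydro-1-benzofuran-3-carboxylate
Product: 12 (2S,3S)-2-[3,4-bis(methoxymethoxy)phenyl]-7-(methoxymethoxy)-2,3-dihydro-1-benzofuran-3-carboxylic acid
Conditions: H2 (1 atm), 10 % Pd/C, EtOAc, rt, short contact time
Reagents that add atoms: none
Why: Catalytic hydrogenolysis of the benzyl ester frees the acid under neutral conditions, which avoids the base-induced β-elimination of O1 that saponification would risk and leaves the MOM acetals and both stereocentres untouched.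

Step 8
Reactants: 13 (R)-3-(3,4-dihydroxyphenyl)-2-hydroxypropanoic acid (danshensu)
Product: 14 4-methoxybenzyl (2R)-3-{3,4-bis[(4-methoxybenzyl)oxy]phenyl}-2-hydroxypropanoate
Conditions: PMBCl (3.3 equiv), K2CO3 (3.5 equiv), n-Bu4NI (cat.), DMF, Ar, rt → 40 °C
Reagents that add atoms: 4-methoxybenzyl chloride (PMBCl), COc1ccc(CCl)cc1
Why: Williamson ether synthesis and carboxylate alkylation: K2CO3 ionises only the two phenols and the acid, so the secondary alcohol should stay free, and the stereocentre of the chiral-pool acid is not involved.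

Step 9
Reactants: 14 4-methoxybenzyl (2R)-3-{3,4-bis[(4-methoxybenzyl)oxy]phenyl}-2-hydroxypropanoate
Product: 15 4-methoxybenzyl (2R)-2-(acryloyloxy)-3-{3,4-bis[(4-methoxybenzyl)oxy]phenyl}propanoate
Conditions: acryloyl chloride, Et3N, CH2Cl2, −20 → 0 °C
Reagents that add atoms: acryloyl chloride, C=CC(=O)Cl
Why: Esterification of the only free hydroxyl group with an acid chloride, with retention at the carbinol carbon because the C–O bond is not broken.

Step 10
Reactants: 12 (2S,3S)-2-[3,4-bis(methoxymethoxy)phenyl]-7-(methoxymethoxy)-2,3-dihydro-1-benzofuran-3-carboxylic acid; 15 4-methoxybenzyl (2R)-2-(acryloyloxy)-3-{3,4-bis[(4-methoxybenzyl)oxy]phenyl}propanoate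
Product: 16 (2S,3S)-2-[3,4-bis(methoxymethoxy)phenyl]-7-(methoxymethoxy)-4-[(E)-3-oxo-3-{[(2R)-1-oxo-1-[(4-methoxybenzyl)oxy]-3-{3,4-bis[(4-methoxybenzyl)oxy]phenyl}propan-2-yl]oxy}prop-1-enyl]-2,3-dihydro-1-benzofuran-3-carboxylic acid
Conditions: Pd(OAc)2 (10 mol %), Ac-Ile-OH (20 mol %), KHCO3 (2 equiv), t-AmylOH, O2 (1 atm), 85 °C; cold 0.5 M HCl work-up
Reagents that add atoms: none
Why: Carboxylate-directed Pd(II)-catalysed C–H olefination (Fujiwara–Moritani reaction accelerated by a mono-N-protected amino acid ligand, O2 as terminal oxidant), established for phenylacetic acids including 2-aryl-2,3-dihydrobenzofuran-3-carboxylic acids: the six-membered palladacycle reaches only C4–H, and syn insertion followed by syn β-hydride elimination gives the E-alkene without touching the three stereocentres.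

Step 11
Reactants: 16 C4-olefinated (2S,3S)-dihydrobenzofuran-3-carboxylic acid
Product: 17 methyl ester of 16 (fully protected monomethyl lithospermate; 2S,3S and 2R in the lactate, E-alkene)
Conditions: MeI, KHCO3, DMF, rt
Reagents that add atoms: methyl iodide, CI
Why: SN2 alkylation of the single carboxylate with methyl iodide under bicarbonate, a base too weak to trigger β-elimination of O1, and any C3 epimerisation would only return the favoured trans isomer.

Step 12
Reactants: 17 fully protected monomethyl lithospermate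
Product: 18 monomethyl lithospermate
Conditions: TFA/CH2Cl2 (1:3), 1,3,5-trimethoxybenzene (excess), Ar, 0 °C → rt; reversed-phase purification
Reagents that add atoms: none
Why: SN1-type acidolysis: the PMB ethers, the PMB ester and the MOM acetals ionise in TFA to stabilised cations that trimethoxybenzene intercepts irreversibly (Friedel–Crafts alkylation), whereas the methyl ester, the cinnamate, the secondary acyloxy centre and the C2–O1 bond (its ionisation disfavoured by the adjacent C3 ester) should persist, so no stereocentre is touched.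

Compound list
1 | 3-iodophenol | Oc1cccc(I)c1 | starting material
2 | 1-iodo-3-(methoxymethoxy)benzene | COCOc1cccc(I)c1 | intermediate
3 | [2-iodo-6-(methoxymethoxy)phenyl]lithium | [Li]c1c(I)cccc1OCOC | intermediate
4 | 2-bromo-1-iodo-3-(methoxymethoxy)benzene | COCOc1cccc(I)c1Br | intermediate
5 | 3',4'-dihydroxyacetophenone | CC(=O)c1ccc(O)c(O)c1 | starting material
6 | 1-[3,4-bis(methoxymethoxy)phenyl]ethanone | CC(=O)c1ccc(OCOC)c(OCOC)c1 | intermediate
7 | benzyl 3-[3,4-bis(methoxymethoxy)phenyl]-3-oxopropanoate | O=C(CC(=O)c1ccc(OCOC)c(OCOC)c1)OCc1ccccc1 | intermediate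
8 | benzyl 2-[2-bromo-3-(methoxymethoxy)phenyl]-3-[3,4-bis(methoxymethoxy)phenyl]-3-oxopropanoate (enolisable, no defined configuration) | O=C(OCc1ccccc1)C(c1cccc(OCOC)c1Br)C(=O)c1ccc(OCOC)c(OCOC)c1 | intermediate
9 | benzyl 2-[3,4-bis(methoxymethoxy)phenyl]-7-(methoxymethoxy)-1-benzofuran-3-carboxylate | O=C(OCc1ccccc1)c1c(-c2ccc(OCOC)c(OCOC)c2)oc2c(OCOC)cccc12 | intermediate
10 | benzyl (2S,3R)-2-[3,4-bis(methoxymethoxy)phenyl]-7-(methoxymethoxy)-2,3-dihydro-1-benzofuran-3-carboxylate (cis) | O=C(OCc1ccccc1)[C@@H]1c2cccc(OCOC)c2O[C@@H]1c1ccc(OCOC)c(OCOC)c1 | intermediate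
11 | benzyl (2S,3S)-2-[3,4-bis(methoxymethoxy)phenyl]-7-(methoxymethoxy)-2,3-dihydro-1-benzofuran-3-carboxylate (trans) | O=C(OCc1ccccc1)[C@H]1c2cccc(OCOC)c2O[C@@H]1c1ccc(OCOC)c(OCOC)c1 | intermediate
12 | (2S,3S)-2-[3,4-bis(methoxymethoxy)phenyl]-7-(methoxymethoxy)-2,3-dihydro-1-benzofuran-3-carboxylic acid | OC(=O)[C@H]1c2cccc(OCOC)c2O[C@@H]1c1ccc(OCOC)c(OCOC)c1 | intermediate
13 | (R)-3-(3,4-dihydroxyphenyl)-2-hydroxypropanoic acid (danshensu) | O[C@H](Cc1ccc(O)c(O)c1)C(=O)O | starting material
14 | 4-methoxybenzyl (2R)-3-{3,4-bis[(4-methoxybenzyl)oxy]phenyl}-2-hydroxypropanoate | O[C@H](Cc1ccc(OCc2ccc(OC)cc2)c(OCc2ccc(OC)cc2)c1)C(=O)OCc1ccc(OC)cc1 | intermediate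
15 | 4-methoxybenzyl (2R)-2-(acryloyloxy)-3-{3,4-bis[(4-methoxybenzyl)oxy]phenyl}propanoate | C=CC(=O)O[C@H](Cc1ccc(OCc2ccc(OC)cc2)c(OCc2ccc(OC)cc2)c1)C(=O)OCc1ccc(OC)cc1 | intermediate
16 | C4-(E)-olefinated (2S,3S)-dihydrobenzofuran-3-carboxylic acid carrying the (2R)-tris-PMB danshensu ester | OC(=O)[C@H]1c2c(/C=C/C(=O)O[C@H](Cc3ccc(OCc4ccc(OC)cc4)c(OCc4ccc(OC)cc4)c3)C(=O)OCc3ccc(OC)cc3)ccc(OCOC)c2O[C@@H]1c1ccc(OCOC)c(OCOC)c1 | intermediate
17 | methyl ester of 16 (fully protected monomethyl lithospermate) | COC(=O)[C@H]1c2c(/C=C/C(=O)O[C@H](Cc3ccc(OCc4ccc(OC)cc4)c(OCc4ccc(OC)cc4)c3)C(=O)OCc3ccc(OC)cc3)ccc(OCOC)c2O[C@@H]1c1ccc(OCOC)c(OCOC)c1 | intermediate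
18 | monomethyl lithospermate | COC(=O)[C@H]1c2c(/C=C/C(=O)O[C@H](Cc3ccc(O)c(O)c3)C(=O)O)ccc(O)c2O[C@@H]1c1ccc(O)c(O)c1 | target

Total step count: 12. Longest linear sequence: 8 steps (1, 2, 5, 6, 7, 10, 11, 12).

Steps most likely to fail

Step 6. Turnover at the tetrasubstituted, ester-conjugated C2=C3 bond may be sluggish. Facial discrimination may be poor, and β-elimination of O1 may compete during the epimerisation. The fallback uses known chemistry, sets out from 9 and returns at 12. Dissolving-metal conjugate reduction (Mg, MeOH/THF, 0 °C → rt), a known reduction of 2-arylbenzofuran-3-carboxylates, should give, with ester exchange, the racemic trans methyl ester F1. Me3SnOH (1,2-dichloroethane, 80 °C) should cleave it without ring opening to the racemic trans acid F2. Crystallisation with 1-phenylethylamine (using the enantiomer that gives the less soluble salt with the 2S,3S acid) should give the diastereomerically pure ammonium salt F3, and mild acidification releases 12.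

Step 5. The ring closure may stall at the hindered C–Br site. Retro-Claisen deacylation of the C-arylated intermediate or hydrodehalogenation may consume material. The fallback sets out from 4 and 6 and returns at 9; it moves the ester out of the annulation. A palladium-catalysed one-pot ketone α-arylation and intramolecular enolate O-arylation (Pd2(dba)3, DPEphos, Cs2CO3, toluene, 110 °C) still forms both ring bonds in one operation. It uses an enolate that cannot deacylate and should give the 3-unsubstituted 2-arylbenzofuran F4. NBS (MeCN, 0 °C) should brominate the nucleophilic C3 to the 3-bromobenzofuran F5. Palladium-catalysed benzyloxycarbonylation (CO, BnOH, Pd(OAc)2, dppf, Et3N, DMF, 90 °C) then gives 9.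

Step 12. Benzylic cations may re-alkylate the liberated catechols, acid may ionise the C2–O1 bond, and the product may oxidise in air during isolation. The fallback sets out from 13 and 12 and returns at 18. It removes all benzylic cation sources, so that the last step becomes a hydrolysis in aqueous acid. O-tert-Butyl-N,N′-diisopropylisourea (THF, rt) should give the tert-butyl ester F6. MOMCl/K2CO3 (acetone, 0 °C) should give the bis-MOM ether F7, and acryloyl chloride/Et3N the acrylate F8. The olefination conditions of step 10 with 12 should give the acid F9, and MeI/KHCO3 the methyl ester F10. TFA/H2O/CH2Cl2 (or 2 M aqueous HCl in THF, 40 °C) should then give 18.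

Further compounds
F1 | step 6 | racemic methyl trans-2-[3,4-bis(methoxymethoxy)phenyl]-7-(methoxymethoxy)-2,3-dihydro-1-benzofuran-3-carboxylate (both enantiomers written) | COC(=O)[C@H]1c2cccc(OCOC)c2O[C@@H]1c1ccc(OCOC)c(OCOC)c1.COC(=O)[C@@H]1c2cccc(OCOC)c2O[C@H]1c1ccc(OCOC)c(OCOC)c1
F2 | step 6 | racemic trans-2-[3,4-bis(methoxymethoxy)phenyl]-7-(methoxymethoxy)-2,3-dihydro-1-benzofuran-3-carboxylic acid (both enantiomers written) | OC(=O)[C@H]1c2cccc(OCOC)c2O[C@@H]1c1ccc(OCOC)c(OCOC)c1.OC(=O)[C@@H]1c2cccc(OCOC)c2O[C@H]1c1ccc(OCOC)c(OCOC)c1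
F3 | step 6 | 1-phenylethylammonium (2S,3S)-2-[3,4-bis(methoxymethoxy)phenyl]-7-(methoxymethoxy)-2,3-dihydro-1-benzofuran-3-carboxylate (one diastereomer; amine stereocentre left unspecified in the SMILES) | [O-]C(=O)[C@H]1c2cccc(OCOC)c2O[C@@H]1c1ccc(OCOC)c(OCOC)c1.CC([NH3+])c1ccccc1
F4 | step 5 | 2-[3,4-bis(methoxymethoxy)phenyl]-7-(methoxymethoxy)-1-benzofuran | COCOc1ccc(-c2cc3cccc(OCOC)c3o2)cc1OCOC
F5 | step 5 | 3-bromo-2-[3,4-bis(methoxymethoxy)phenyl]-7-(methoxymethoxy)-1-benzofuran | COCOc1ccc(-c2oc3c(OCOC)cccc3c2Br)cc1OCOC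
F6 | step 12 | tert-butyl (2R)-3-(3,4-dihydroxyphenyl)-2-hydroxypropanoate | O[C@H](Cc1ccc(O)c(O)c1)C(=O)OC(C)(C)C
F7 | step 12 | tert-butyl (2R)-3-[3,4-bis(methoxymethoxy)phenyl]-2-hydroxypropanoate | O[C@H](Cc1ccc(OCOC)c(OCOC)c1)C(=O)OC(C)(C)C
F8 | step 12 | tert-butyl (2R)-2-(acryloyloxy)-3-[3,4-bis(methoxymethoxy)phenyl]propanoate | C=CC(=O)O[C@H](Cc1ccc(OCOC)c(OCOC)c1)C(=O)OC(C)(C)C
F9 | step 12 | C4-(E)-olefinated (2S,3S)-dihydrobenzofuran-3-carboxylic acid carrying the (2R)-bis-MOM danshensu tert-butyl ester | OC(=O)[C@H]1c2c(/C=C/C(=O)O[C@H](Cc3ccc(OCOC)c(OCOC)c3)C(=O)OC(C)(C)C)ccc(OCOC)c2O[C@@H]1c1ccc(OCOC)c(OCOC)c1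
F10 | step 12 | methyl ester of F9 | COC(=O)[C@H]1c2c(/C=C/C(=O)O[C@H](Cc3ccc(OCOC)c(OCOC)c3)C(=O)OC(C)(C)C)ccc(OCOC)c2O[C@@H]1c1ccc(OCOC)c(OCOC)c1
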